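The synthesis rests on disconnecting two adjacent bonds of ring A together: C4'–O and C5'–CHO. The neighbouring hydroxyl (C4') and formyl (C5') groups correspond to the oxygen and carbon of one N,N-dimethylformamide molecule, so a C4'–C5' aryne of ring A can acquire both in a single fluoride-triggered operation, the C6' benzyloxy group directing oxygen to C4'. The precursor is the fully assembled depside with a triflate on C4', a trimethylsilyl group on C5' and benzyl ethers on O6' and on O2 of ring B; the hindered ester link and all five C-methyl groups are already present. Neutral hydrogenolysis then completes the target.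

Key step: step 12

Remarks on the chemistry
- Locants: ring A is the acyl ring (C1' bears the depside carbonyl, C2' and C3' methyl, C4' OH, C5' CHO, C6' OH). Ring B is the phenol ring (C1 CO2Me, C2 OH, C3 CH3, C4 O-acyl, C5 CH3, C6 CH3). The target has no stereocentre.
- Ring B of the target is a 3,5,6-trimethyl resorcylate. Commercial methyl 2,4-dihydroxy-3,6-dimethylbenzoate lacks the C5 methyl, so steps 6 and 7 install it.
- O6' is benzylated before the C4' triflate exists. A free phenoxide beside an aryl–silicon bond that has a triflate on its other side is itself an aryne trigger (base-induced carbon-to-oxygen silyl shift), so benzylation after triflation is avoided.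
- Ring A enters as an aldehyde (reliable regiochemistry in formylation, clean differentiation of the two hydroxyls) and is oxidised to the acid afterwards.
- Assumption: 4,5-dimethylresorcinol and methyl 2,4-dihydroxy-3,6-dimethylbenzoate are taken as commercial.

Step 1
Reactants: 1 4,5-dimethylresorcinol (4,5-dimethylbenzene-1,3-diol); 2 N,N-dimethylformamide
Product: 4 2,4-dihydroxy-5,6-dimethylbenzaldehyde, via aryl iminium salt 3 (not isolated)
Conditions: POCl3 (1.2 equiv), DMF, MeCN, 0 °C to rt; then H2O, 50 °C
Reagents that add atoms: N,N-dimethylformamide (2), CN(C)C=O; water, O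
Why: Vilsmeier–Haack formylation, in which the chloroiminium ion attacks C6 of the resorcinol (para to one hydroxyl, ortho to the other, and less crowded than C2 between the two hydroxyls, as with orcinol) and water hydrolyses iminium 3 to the aldehyde.

Step 2
Reactants: 4 2,4-dihydroxy-5,6-dimethylbenzaldehyde
Product: 5 3-bromo-2,4-dihydroxy-5,6-dimethylbenzaldehyde
Conditions: NBS (1.0 equiv), MeCN, 0 °C
Reagents that add atoms: N-bromosuccinimide, O=C1CCC(=O)N1Br
Why: Electrophilic aromatic bromination at C3, the only unsubstituted ring carbon, which both flanking hydroxyl groups activate.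

Step 3
Reactants: 5 3-bromo-2,4-dihydroxy-5,6-dimethylbenzaldehyde
Product: 6 4-(allyloxy)-3-bromo-2-hydroxy-5,6-dimethylbenzaldehyde
Conditions: allyl bromide (1.05 equiv), K2CO3 (1.05 equiv), acetone, rt
Reagents that add atoms: allyl bromide, C=CCBr
Why: Williamson ether synthesis that is selective for the C4 hydroxyl, because the C2 hydroxyl is held in a hydrogen bond to the formyl group and is the less acidic and less nucleophilic of the two.

Step 4
Reactants: 6 4-(allyloxy)-3-bromo-2-hydroxy-5,6-dimethylbenzaldehyde
Product: 7 4-(allyloxy)-2-(benzyloxy)-3-bromo-5,6-dimethylbenzaldehyde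
Conditions: BnBr (1.5 equiv), K2CO3 (2 equiv), DMF, 60 °C
Reagents that add atoms: benzyl bromide, BrCc1ccccc1
Why: Williamson ether synthesis on the remaining chelated hydroxyl under more forcing conditions; placing the future O6' benzyl group here means the later depside never carries a free C6' phenoxide under base.

Step 5
Reactants: 7 4-(allyloxy)-2-(benzyloxy)-3-bromo-5,6-dimethylbenzaldehyde
Product: 8 4-(allyloxy)-2-(benzyloxy)-3-bromo-5,6-dimethylbenzoic acid
Conditions: NaClO2 (3 equiv), NaH2PO4 (3 equiv), 2-methyl-2-butene (20 equiv), t-BuOH/THF/H2O, rt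
Reagents that add atoms: sodium chlorite, [Na+].[O-]Cl=O
Why: Pinnick oxidation of a hindered aryl aldehyde, in which the trisubstituted alkene scavenges hypochlorous acid far faster than the allyl ether does and the fully substituted, phenol-free ring offers no site for chlorination.

Step 6
Reactants: 9 methyl 2,4-dihydroxy-3,6-dimethylbenzoate
Product: 11 methyl 5-formyl-2,4-dihydroxy-3,6-dimethylbenzoate, via chloro(methoxy)methyl arene 10 (not isolated)
Conditions: TiCl4 (2.5 equiv), Cl2CHOMe (1.5 equiv), CH2Cl2, 0 °C to rt; then 1 M HCl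
Reagents that add atoms: dichloromethyl methyl ether, COC(Cl)Cl; water, O
Why: Rieche formylation, in which titanium bound to the C4 phenol delivers the electrophile to C5, the only free ring carbon, and aqueous acid hydrolyses chloro ether 10 to the aldehyde.

Step 7
Reactants: 11 methyl 5-formyl-2,4-dihydroxy-3,6-dimethylbenzoate
Product: 13 methyl 2,4-dihydroxy-3,5,6-trimethylbenzoate, via benzylic alcohol 12 (not isolated)
Conditions: Et3SiH (3 equiv), TFA, CH2Cl2, 0 °C to rt
Reagents that add atoms: none
Why: Ionic hydrogenation of an aryl aldehyde to a methyl group, in which hydride reduces the protonated aldehyde to alcohol 12 and the ortho and para hydroxyls stabilise the benzylic cation for the second hydride transfer; the fully substituted ring cannot form diarylmethanes.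

Step 8
Reactants: 8 4-(allyloxy)-2-(benzyloxy)-3-bromo-5,6-dimethylbenzoic acid; 13 methyl 2,4-dihydroxy-3,5,6-trimethylbenzoate
Product: 15 methyl 4-{[4-(allyloxy)-2-(benzyloxy)-3-bromo-5,6-dimethylbenzoyl]oxy}-2-hydroxy-3,5,6-trimethylbenzoate, via mixed trifluoroacetic anhydride 14 (not isolated)
Conditions: TFAA (4 equiv), toluene, rt
Reagents that add atoms: none
Why: Esterification through mixed anhydride 14 and its acylium ion, the classical method for doubly ortho-substituted benzoic acids; the linear acylium reaches the C4 hydroxyl of 13 despite its two ortho methyls, while the C2 hydroxyl, hydrogen-bonded to the methyl ester, is not acylated and ring B has no free carbon for C-acylation.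

Step 9
Reactants: 15 methyl 4-{[4-(allyloxy)-2-(benzyloxy)-3-bromo-5,6-dimethylbenzoyl]oxy}-2-hydroxy-3,5,6-trimethylbenzoate
Product: 16 methyl 4-{[4-(allyloxy)-2-(benzyloxy)-3-bromo-5,6-dimethylbenzoyl]oxy}-2-(benzyloxy)-3,5,6-trimethylbenzoate
Conditions: BnBr (2 equiv), K2CO3 (3 equiv), DMF, 50 °C
Reagents that add atoms: benzyl bromide, BrCc1ccccc1
Why: Williamson ether synthesis on the chelated C2 hydroxyl of ring B; ring A has no free phenol, so the base-induced Smiles rearrangement open to depsides with a C6' phenoxide cannot occur, and the fourfold ortho-substituted aryl ester resists carbonate.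

Step 10
Reactants: 16 methyl 4-{[4-(allyloxy)-2-(benzyloxy)-3-bromo-5,6-dimethylbenzoyl]oxy}-2-(benzyloxy)-3,5,6-trimethylbenzoate
Product: 17 methyl 2-(benzyloxy)-4-{[2-(benzyloxy)-3-bromo-4-hydroxy-5,6-dimethylbenzoyl]oxy}-3,5,6-trimethylbenzoate
Conditions: Pd(PPh3)4 (5 mol %), morpholine (5 equiv), THF, rt
Reagents that add atoms: none
Why: Tsuji–Trost deallylation, in which zerovalent palladium ionises the allyl aryl ether to a π-allyl complex that morpholine captures, while the benzyl ethers, both esters and the doubly flanked aryl bromide (slow oxidative addition at room temperature) are untouched.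

Step 11
Reactants: 17 methyl 2-(benzyloxy)-4-{[2-(benzyloxy)-3-bromo-4-hydroxy-5,6-dimethylbenzoyl]oxy}-3,5,6-trimethylbenzoate
Product: 21 methyl 2-(benzyloxy)-4-{[2-(benzyloxy)-5,6-dimethyl-4-(trifluoromethylsulfonyloxy)-3-(trimethylsilyl)benzoyl]oxy}-3,5,6-trimethylbenzoate (C4' triflate, C5' SiMe3), via trimethylsilyl ether 18 (not isolated), via aryllithium 19 (not isolated), via lithium phenoxide 20 (not isolated)
Conditions: HMDS, THF, 65 °C, then evaporation; n-BuLi (1.1 equiv), THF, −95 to −78 °C; Tf2O (1.3 equiv), −95 to −78 °C; aq. NaHCO3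
Reagents that add atoms: hexamethyldisilazane, C[Si](C)(C)N[Si](C)(C)C; trifluoromethanesulfonic anhydride, O=S(=O)(OS(=O)(=O)C(F)(F)F)C(F)(F)F
Why: Standard three-stage preparation of an ortho-silyl aryl triflate: O-silylation gives 18, bromine–lithium exchange at C5' (faster at −95 °C than addition of n-BuLi to the doubly ortho-substituted ester carbonyls) gives 19, a retro-Brook 1,3 oxygen-to-carbon silyl shift gives phenoxide 20, and Tf2O traps it, so the triflate appears only after O6' is benzylated.

Step 12
Reactants: 21 methyl 2-(benzyloxy)-4-{[2-(benzyloxy)-5,6-dimethyl-4-(trifluoromethylsulfonyloxy)-3-(trimethylsilyl)benzoyl]oxy}-3,5,6-trimethylbenzoate; 2 N,N-dimethylformamide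
Product: 24 methyl 2-(benzyloxy)-4-{[2-(benzyloxy)-3-formyl-4-hydroxy-5,6-dimethylbenzoyl]oxy}-3,5,6-trimethylbenzoate (di-O-benzyl pseudocyphellarin A), via C4'–C5' aryne 22 (not isolated), via benzoxete aminal 23 (not isolated)
Conditions: CsF (3 equiv), anhydrous DMF (0.02 M), rt; then H2O
Reagents that add atoms: N,N-dimethylformamide (2), CN(C)C=O; water, O
Why: Fluoride attacks silicon of 21 and the C4' triflate departs to give aryne 22; the oxygen of N,N-dimethylformamide adds to C4', the C5' aryl anion closes on the iminium carbon (4-exo-trig, a formal [2+2] addition) to give benzoxete 23, and water opens and hydrolyses this four-membered aminal to the C4' phenol and C5' aldehyde, so no ring persists. The closest known reaction is the insertion of arynes from ortho-silyl aryl triflates into the C=O bond of formamides, which gives salicylaldehydes on hydrolysis. No stereocentre is formed, since the aminal carbon of 23 is transient and racemic. The step needs regioselectivity (oxygen at C4', carbon at C5'): the C6' benzyloxy group, helped by the C1' ester, stabilises negative charge at C5' inductively and distorts the aryne so that C4' is the more linear, more electrophilic carbon, as in 3-alkoxyarynes. It also needs chemoselectivity for the amide over other nucleophiles, which is secured by using the amide as solvent under anhydrous conditions and by having both remaining hydroxyls as benzyl ethers. The nearly neutral fluoride conditions are tolerated by the hindered depside ester and the methyl ester, and the hydrogen-bonded formyl–phenol pair is made last.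

Step 13
Reactants: 24 di-O-benzyl pseudocyphellarin A
Product: 25 pseudocyphellarin A, methyl 4-[(3-formyl-2,4-dihydroxy-5,6-dimethylbenzoyl)oxy]-2-hydroxy-3,5,6-trimethylbenzoate
Conditions: H2 (1 atm), 10% palladium on carbon, EtOAc, rt
Reagents that add atoms: none
Why: Catalytic hydrogenolysis of the two aryl benzyl ethers under neutral conditions; the formyl group, held between two hydrogen-bonding hydroxyls, and the aryl ester should not be reduced at 1 atm if the reaction is stopped after uptake of two equivalents, and the absence of base protects the depside with its free C6' hydroxyl from rearrangement.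

Compound list
1 | 4,5-dimethylresorcinol (4,5-dimethylbenzene-1,3-diol) | Cc1cc(O)cc(O)c1C | starting material
2 | N,N-dimethylformamide | CN(C)C=O | starting material
3 | (2,4-dihydroxy-5,6-dimethylbenzylidene)dimethyliminium salt, shown as chloride | C[N+](C)=Cc1c(C)c(C)c(O)cc1O.[Cl-] | intermediate (not isolated)
4 | 2,4-dihydroxy-5,6-dimethylbenzaldehyde | O=Cc1c(C)c(C)c(O)cc1O | intermediate
5 | 3-bromo-2,4-dihydroxy-5,6-dimethylbenzaldehyde | O=Cc1c(C)c(C)c(O)c(Br)c1O | intermediate
6 | 4-(allyloxy)-3-bromo-2-hydroxy-5,6-dimethylbenzaldehyde | O=Cc1c(C)c(C)c(OCC=C)c(Br)c1O | intermediate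
7 | 4-(allyloxy)-2-(benzyloxy)-3-bromo-5,6-dimethylbenzaldehyde | O=Cc1c(C)c(C)c(OCC=C)c(Br)c1OCc2ccccc2 | intermediate
8 | 4-(allyloxy)-2-(benzyloxy)-3-bromo-5,6-dimethylbenzoic acid | OC(=O)c1c(C)c(C)c(OCC=C)c(Br)c1OCc2ccccc2 | intermediate
9 | methyl 2,4-dihydroxy-3,6-dimethylbenzoate | COC(=O)c1c(C)cc(O)c(C)c1O | starting material
10 | methyl 5-[chloro(methoxy)methyl]-2,4-dihydroxy-3,6-dimethylbenzoate (racemic) | COC(=O)c1c(C)c(C(Cl)OC)c(O)c(C)c1O | intermediate (not isolated)
11 | methyl 5-formyl-2,4-dihydroxy-3,6-dimethylbenzoate | COC(=O)c1c(C)c(C=O)c(O)c(C)c1O | intermediate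
12 | methyl 2,4-dihydroxy-5-(hydroxymethyl)-3,6-dimethylbenzoate | COC(=O)c1c(C)c(CO)c(O)c(C)c1O | intermediate (not isolated)
13 | methyl 2,4-dihydroxy-3,5,6-trimethylbenzoate | COC(=O)c1c(C)c(C)c(O)c(C)c1O | intermediate
14 | 4-(allyloxy)-2-(benzyloxy)-3-bromo-5,6-dimethylbenzoic trifluoroacetic anhydride | O=C(OC(=O)C(F)(F)F)c1c(C)c(C)c(OCC=C)c(Br)c1OCc2ccccc2 | intermediate (not isolated)
15 | methyl 4-{[4-(allyloxy)-2-(benzyloxy)-3-bromo-5,6-dimethylbenzoyl]oxy}-2-hydroxy-3,5,6-trimethylbenzoate | COC(=O)c1c(C)c(C)c(OC(=O)c2c(C)c(C)c(OCC=C)c(Br)c2OCc3ccccc3)c(C)c1O | intermediate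
16 | methyl 4-{[4-(allyloxy)-2-(benzyloxy)-3-bromo-5,6-dimethylbenzoyl]oxy}-2-(benzyloxy)-3,5,6-trimethylbenzoate | COC(=O)c1c(C)c(C)c(OC(=O)c2c(C)c(C)c(OCC=C)c(Br)c2OCc3ccccc3)c(C)c1OCc4ccccc4 | intermediate
17 | methyl 2-(benzyloxy)-4-{[2-(benzyloxy)-3-bromo-4-hydroxy-5,6-dimethylbenzoyl]oxy}-3,5,6-trimethylbenzoate | COC(=O)c1c(C)c(C)c(OC(=O)c2c(C)c(C)c(O)c(Br)c2OCc3ccccc3)c(C)c1OCc4ccccc4 | intermediate
18 | C4' trimethylsilyl ether of 17 | COC(=O)c1c(C)c(C)c(OC(=O)c2c(C)c(C)c(O[Si](C)(C)C)c(Br)c2OCc3ccccc3)c(C)c1OCc4ccccc4 | intermediate (not isolated)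
19 | C5' aryllithium bearing the C4' trimethylsilyl ether | COC(=O)c1c(C)c(C)c(OC(=O)c2c(C)c(C)c(O[Si](C)(C)C)c([Li])c2OCc3ccccc3)c(C)c1OCc4ccccc4 | intermediate (not isolated)
20 | lithium C4' phenoxide bearing C5' trimethylsilyl | COC(=O)c1c(C)c(C)c(OC(=O)c2c(C)c(C)c(O[Li])c([Si](C)(C)C)c2OCc3ccccc3)c(C)c1OCc4ccccc4 | intermediate (not isolated)
21 | methyl 2-(benzyloxy)-4-{[2-(benzyloxy)-5,6-dimethyl-4-(trifluoromethylsulfonyloxy)-3-(trimethylsilyl)benzoyl]oxy}-3,5,6-trimethylbenzoate (key-step precursor) | COC(=O)c1c(C)c(C)c(OC(=O)c2c(C)c(C)c(OS(=O)(=O)C(F)(F)F)c([Si](C)(C)C)c2OCc3ccccc3)c(C)c1OCc4ccccc4 | intermediate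
22 | C4'–C5' aryne of the dibenzyl depside | COC(=O)c1c(C)c(C)c(OC(=O)C2=C(OCc3ccccc3)C#CC(C)=C2C)c(C)c1OCc4ccccc4 | intermediate (not isolated)
23 | 2-(dimethylamino)-2H-benzoxete fused at C4'–C5' (oxygen on C4', aminal carbon on C5'; racemic) | COC(=O)c1c(C)c(C)c(OC(=O)c2c(C)c(C)c3OC(N(C)C)c3c2OCc4ccccc4)c(C)c1OCc5ccccc5 | intermediate (not isolated)
24 | di-O-benzyl pseudocyphellarin A, methyl 2-(benzyloxy)-4-{[2-(benzyloxy)-3-formyl-4-hydroxy-5,6-dimethylbenzoyl]oxy}-3,5,6-trimethylbenzoate | COC(=O)c1c(C)c(C)c(OC(=O)c2c(C)c(C)c(O)c(C=O)c2OCc3ccccc3)c(C)c1OCc4ccccc4 | intermediate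
25 | pseudocyphellarin A | COC(=O)c1c(C)c(C)c(OC(=O)c2c(C)c(C)c(O)c(C=O)c2O)c(C)c1O | target

Total step count: 13.
Longest linear sequence: 11 steps (steps 1–5 and 8–13, from 4,5-dimethylresorcinol); steps 6 and 7 form the ring B branch.

Steps most likely to fail

1. Step 12 (aryne insertion into the amide C=O).
What may go wrong: fluoride may attack sulfur in the crowded, fully substituted ring and strip the triflyl group without forming the aryne. The aryne may be captured by fluoride, or by phenoxide arising from premature hydrolysis, which leads to over-arylation. The C3' methyl may erode the preference for oxygen attack at C4'.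
Fallback: set out from 16. Bromine–lithium exchange with n-BuLi in THF at −95 °C (the conditions already used in step 11) gives the C5' aryllithium of the allyl ether F1. Quenching with N,N-dimethylformamide as a formyl cation equivalent, then aqueous NH4Cl, gives methyl 4-{[4-(allyloxy)-2-(benzyloxy)-3-formyl-5,6-dimethylbenzoyl]oxy}-2-(benzyloxy)-3,5,6-trimethylbenzoate F2. Deallylation with Pd(PPh3)4 and TolSO2Na (sodium p-toluenesulfinate, a scavenger that does not condense with the aldehyde) in THF/MeOH at rt releases the C4' hydroxyl and returns to the route at 24.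

2. Step 11 (silylation, bromine–lithium exchange, retro-Brook shift, triflation).
What may go wrong: n-BuLi may add to an ester carbonyl or deprotonate a benzylic position in competition with exchange, and the silyl shift may be incomplete before triflation.
Fallback: set out from 16. Bromine–magnesium exchange with i-PrMgCl·LiCl in THF (0 °C to rt), which tolerates esters, gives the C5' arylmagnesium chloride F3. Trapping with Me3SiCl gives the C5' trimethylsilyl allyl ether F4. Deallylation with Pd(PPh3)4 and morpholine gives the C4' phenol bearing C5' trimethylsilyl F5. Triflation with Tf2O and pyridine in CH2Cl2 at 0 °C returns to the route at 21.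

3. Step 8 (formation of the fourfold ortho-substituted aryl ester).
What may go wrong: acylation of the doubly ortho-methylated C4 hydroxyl may stall, or the acidic acylium conditions may cleave the ortho benzyl ether.
Fallback: set out from 8. Oxalyl chloride with catalytic DMF in CH2Cl2 gives 4-(allyloxy)-2-(benzyloxy)-3-bromo-5,6-dimethylbenzoyl chloride F6. This is added to the sodium C4 phenoxide of 13 (NaH, 1.0 equiv, THF, 0 °C to rt; the non-chelated, more acidic hydroxyl is deprotonated first), which changes the activation from an acylium ion under acid to an acyl chloride attacked by a pre-formed phenoxide under base. The sequence returns to the route at 15.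

Further compounds
F1 | step 12 | C5' aryllithium of the allyl ether (from 16) | COC(=O)c1c(C)c(C)c(OC(=O)c2c(C)c(C)c(OCC=C)c([Li])c2OCc3ccccc3)c(C)c1OCc4ccccc4
F2 | step 12 | methyl 4-{[4-(allyloxy)-2-(benzyloxy)-3-formyl-5,6-dimethylbenzoyl]oxy}-2-(benzyloxy)-3,5,6-trimethylbenzoate | COC(=O)c1c(C)c(C)c(OC(=O)c2c(C)c(C)c(OCC=C)c(C=O)c2OCc3ccccc3)c(C)c1OCc4ccccc4
F3 | step 11 | C5' arylmagnesium chloride (from 16) | COC(=O)c1c(C)c(C)c(OC(=O)c2c(C)c(C)c(OCC=C)c([Mg]Cl)c2OCc3ccccc3)c(C)c1OCc4ccccc4
F4 | step 11 | C5' trimethylsilyl allyl ether | COC(=O)c1c(C)c(C)c(OC(=O)c2c(C)c(C)c(OCC=C)c([Si](C)(C)C)c2OCc3ccccc3)c(C)c1OCc4ccccc4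
F5 | step 11 | C4' phenol bearing C5' trimethylsilyl | COC(=O)c1c(C)c(C)c(OC(=O)c2c(C)c(C)c(O)c([Si](C)(C)C)c2OCc3ccccc3)c(C)c1OCc4ccccc4
F6 | step 8 | 4-(allyloxy)-2-(benzyloxy)-3-bromo-5,6-dimethylbenzoyl chloride | O=C(Cl)c1c(C)c(C)c(OCC=C)c(Br)c1OCc2ccccc2
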